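**Strategy**

Everything rests on cutting the Z‑configured C4=C5 bond and re‑joining C4 and C5 through sulfur: the strained trisubstituted alkene of the furanone‑bridged ten‑membered carbocycle (C1–C10, with the C3–O–C10 bridge) is made last by Ramberg–Bäcklund contraction of an eleven‑membered cyclic sulfone, exploiting the acidity of C4–H next to the furanone. In one operation the key step forms the C4–C5 bond, sets the Z geometry and delivers the carbocycle. Its precursor has sulfur between C4 and C5, a free C6 hydroxyl that arises when a C4 thiolate opens a C5–C6 epoxide, and the lactone masked as C8 and C12 silyl ethers; C10 comes from (S)‑lactic acid, C7/C8 from an Evans aldol.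

Key step: step 22

Remark: carbon locants C1–C13 are those of the target skeleton (C1 ketone, C3 enol‑ether carbon, C10 quaternary, C11–C13 lactone unit). Amide 28 is used as the racemate, so 30–37 are carried as mixtures of C4 epimers; they converge in step 22, where C4 becomes trigonal.

**Route**

Step 1
Reactants: 1 (S)-lactic acid
Product: 2 (2S,5S)-2-tert-butyl-5-methyl-1,3-dioxolan-4-one
Conditions: t-BuCHO, TsOH·H2O (cat.), pentane, reflux, Dean–Stark; crystallisation from pentane, −78 °C
Reagents that add atoms: pivalaldehyde, CC(C)(C)C=O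
Why: Acid-catalysed acetalisation (self-regeneration of stereocentres) should give mainly the cis-dioxolanone, purified by cold crystallisation, so that the lactate configuration is stored at the acetal carbon.

Step 2
Reactants: 2 cis-dioxolanone; 3 allyl bromide
Product: 5 (2S,5R)-2-tert-butyl-5-methyl-5-(prop-2-en-1-yl)-1,3-dioxolan-4-one, via lithium enolate 4 (not isolated)
Conditions: LiN(iPr)2, THF, −78 °C; then 3, −78 → −20 °C
Reagents that add atoms: none
Why: Enolate alkylation anti to the tert-butyl group (Seebach alkylation) should set the C10 quaternary centre with net retention of the lactate configuration.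

Step 3
Reactants: 5 allyl dioxolanone
Product: 6 (2S,5R)-2-tert-butyl-5-methyl-5-(prop-2-en-1-yl)-1,3-dioxolan-4-ol (both C4 epimers)
Conditions: iBu2AlH, CH2Cl2, −78 °C; Rochelle salt
Reagents that add atoms: none
Why: Half-reduction of the lactone-type carbonyl should stop at the aluminium hemiacetal at low temperature and give the lactol.

Step 4
Reactants: 6 lactol
Product: 8 (3R)-3-methylhex-5-en-1-yn-3-ol, via hydroxy aldehyde 7 (not isolated)
Conditions: dimethyl (1-diazo-2-oxopropyl)phosphonate (excess), K2CO3, MeOH, 0 °C → rt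
Reagents that add atoms: dimethyl (1-diazo-2-oxopropyl)phosphonate, CC(=O)C(=[N+]=[N-])P(=O)(OC)OC
Why: Ohira–Bestmann homologation of a lactol: in basic methanol the hemiacetal opens with loss of pivalaldehyde and the α-hydroxy aldehyde should be converted into the terminal alkyne without touching the quaternary centre, the excess reagent covering the pivalaldehyde released.

Step 5
Reactants: 8 alkynol
Product: 9 (3R)-3-methyl-3-[(trimethylsilyl)oxy]hex-5-en-1-yne
Conditions: Me3SiCl, imidazole, CH2Cl2, 0 °C → rt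
Reagents that add atoms: chlorotrimethylsilane, C[Si](C)(C)Cl
Why: Silylation of the tertiary propargylic alcohol with the small trimethylsilyl group should be easy and masks the hydroxyl for the aldol step.

Step 6
Reactants: 9 silyl ether
Product: 11 (3R)-3-methyl-3-[(trimethylsilyl)oxy]pent-4-ynal, via ozonide 10 (not isolated)
Conditions: O3, CH2Cl2, −78 °C (Sudan Red 7B end point); then PPh3, −78 °C → rt
Reagents that add atoms: ozone, [O-][O+]=O
Why: Ozonolysis with reductive work-up should cleave the terminal alkene much faster than the alkyne and give the non-epimerisable C8 aldehyde.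

Step 7
Reactants: 12 4-methyl hydrogen itaconate
Product: 14 methyl 3-(hydroxymethyl)but-3-enoate, via isobutyl carbonic mixed anhydride 13 (not isolated)
Conditions: i-BuOCOCl, N-methylmorpholine, THF, −15 °C; then NaBH4, H2O, 0 °C
Reagents that add atoms: none
Why: Mixed-anhydride activation followed by borohydride reduction should reduce only the conjugated carboxylic acid in the 1,2-sense and leave the methyl ester.

Step 8
Reactants: 14 hydroxy ester
Product: 15 methyl 3-({[tert-butyl(dimethyl)silyl]oxy}methyl)but-3-enoate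
Conditions: t-BuMe2SiCl, imidazole, CH2Cl2, 0 °C → rt
Reagents that add atoms: tert-butyl(chloro)dimethylsilane, CC(C)(C)[Si](C)(C)Cl
Why: Standard silylation of a primary allylic alcohol, done promptly so that lactonisation of the γ-hydroxy ester cannot compete.

Step 9
Reactants: 15 silyloxy ester
Product: 16 3-({[tert-butyl(dimethyl)silyl]oxy}methyl)but-3-enoic acid
Conditions: LiOH, THF/H2O, 0 °C; then 1 M HCl to pH 4, 0 °C
Reagents that add atoms: lithium hydroxide, [Li+].[OH-]
Why: Saponification at 0 °C should cleave the methyl ester faster than base can move the β,γ-double bond into conjugation.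

Step 10
Reactants: 16 acid; 17 (4R)-4-benzyl-1,3-oxazolidin-2-one
Product: 19 (4R)-4-benzyl-3-[3-({[tert-butyl(dimethyl)silyl]oxy}methyl)but-3-enoyl]-1,3-oxazolidin-2-one, via pivalic mixed anhydride 18 (not isolated)
Conditions: t-BuCOCl, Et3N, THF, −20 °C; then 17, LiCl, −20 °C → rt
Reagents that add atoms: none
Why: N-acylation through the pivalic mixed anhydride under LiCl activation needs no strong base and should give the β,γ-unsaturated imide without isomerisation.

Step 11
Reactants: 19 imide; 11 aldehyde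
Product: 21 syn-aldol imide (7R; 8S; 10R), via dibutylboron Z-enolate 20 (not isolated)
Conditions: n-Bu2BOTf, i-Pr2NEt, CH2Cl2, −78 → 0 °C; then 11, −78 → 0 °C; pH 7 buffer, MeOH, H2O2
Reagents that add atoms: none
Why: Evans syn-aldol: the Z-boron dienolate should react at its α-carbon through a Zimmerman–Traxler chair on the face dictated by the (R)-benzyl auxiliary, which sets C7 and C8 together (7,8-syn) irrespective of the remote C10 centre.

Step 12
Reactants: 21 aldol imide
Product: 22 Weinreb amide (7R; 8S; 10R)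
Conditions: MeNH(OMe)·HCl, AlMe3, CH2Cl2, −20 → 0 °C; Rochelle salt
Reagents that add atoms: N,O-dimethylhydroxylamine hydrochloride, Cl.CNOC
Why: Aluminium-amide transamination to the Weinreb amide, directed by the free C8 hydroxyl, should cleave the exocyclic acyl bond and release the auxiliary without epimerising C7.

Step 13
Reactants: 22 Weinreb amide
Product: 23 chloromethyl ketone (7R; 8S; 10R)
Conditions: ICH2Cl, MeLi·LiBr (excess), THF/Et2O, −78 °C; sat. NH4Cl
Reagents that add atoms: chloroiodomethane, ClCI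
Why: The lithium carbenoid LiCH2Cl generated in situ should add once to the Weinreb amide because the chelated tetrahedral adduct survives until the quench, the extra equivalents being consumed by the O–H and alkyne C–H.

Step 14
Reactants: 23 β-hydroxy ketone (used crude)
Product: 24 anti-1,3-diol chlorohydrin (6R; 7R; 8S; 10R)
Conditions: Me4NBH(OAc)3, MeCN/AcOH, −30 → −20 °C
Reagents that add atoms: none
Why: Evans–Saksena reduction: intramolecular hydride delivery from the C8 alkoxy(acetoxy)borohydride should set C6 with the 6,8-anti relationship under acidic conditions that do not epimerise C7.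

Step 15
Reactants: 24 chlorohydrin
Product: 25 terminal epoxide diol (6R; 7R; 8S; 10R)
Conditions: K2CO3, MeOH, 0 °C → rt
Reagents that add atoms: none
Why: Williamson closure of the vicinal chlorohydrin (3-exo-tet, retention at C6) should outpace attack of the C8 hydroxyl on C5, and methanolysis removes the tertiary trimethylsilyl ether in the same pot.

Step 16
Reactants: 25 epoxide diol
Product: 26 C8 tert-butyldimethylsilyl ether (6R; 7S; 8S; 10R)
Conditions: t-BuMe2SiCl, imidazole, DMAP (cat.), DMF, rt
Reagents that add atoms: tert-butyl(chloro)dimethylsilane, CC(C)(C)[Si](C)(C)Cl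
Why: The secondary C8 hydroxyl should be silylated selectively over the tertiary propargylic C10 hydroxyl under conditions that leave the epoxide alone.

Step 17
Reactants: 27 2-chloropropanoyl chloride
Product: 28 2-chloro-N-methoxy-N-methylpropanamide
Conditions: MeNH(OMe)·HCl, pyridine, CH2Cl2, 0 °C → rt
Reagents that add atoms: N,O-dimethylhydroxylamine hydrochloride, Cl.CNOC
Why: Simple amidation of an acid chloride gives the Weinreb amide that carries C3, C4 and the C4 leaving group.

Step 18
Reactants: 26 alkynol; 28 Weinreb amide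
Product: 30 γ-hydroxy ynone (C4 epimers), via dilithium alkoxide acetylide 29 (not isolated)
Conditions: n-BuLi (2.1 equiv), THF, −78 °C; then 28, −78 → −40 °C; sat. NH4Cl
Reagents that add atoms: none
Why: Acylation of a lithium acetylide by a Weinreb amide should stop at the ynone, and the low temperature preserves the epoxide and the α-chloride.

Step 19
Reactants: 30 γ-hydroxy ynone
Product: 31 5-(1-chloroethyl)-3(2H)-furanone epoxide (C4 epimers)
Conditions: Ph3PAuNTf2 (5 mol %), toluene, H2O (1 equiv), rt
Reagents that add atoms: none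
Why: Gold-catalysed cycloisomerisation of a γ-hydroxy ynone: π-activation directs water to the alkyne carbon remote from the carbonyl (C1), and the hydroxy diketone cyclodehydrates through the C10 hydroxyl onto C3, so the furanone forms with C10 unchanged and without a nucleophile that could displace the chloride.

Step 20
Reactants: 31 chloride epoxide
Product: 34 eleven-membered cyclic hydroxy sulfide (C4 epimers), via C4 thioacetate 32 (not isolated), via caesium thiolate 33 (not isolated)
Conditions: KSC(O)CH3, DMF, 0 °C; then slow addition to Cs2CO3, MeOH/DMF (degassed, 2 mM), rt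
Reagents that add atoms: potassium thioacetate, CC(=O)[S-].[K+]
Why: SN2 displacement of the activated C4 chloride by thioacetate, then methanolysis at high dilution frees the caesium thiolate, which should open the terminal epoxide at C5 (intramolecular thiol–epoxide opening, caesium-thiolate macrocyclisation) to close the thia-ring and leave the C6 hydroxyl free without any protecting-group step.

Step 21
Reactants: 34 cyclic sulfide
Product: 35 eleven-membered cyclic sulfone (C4 epimers)
Conditions: (NH4)6Mo7O24·4H2O (cat.), 30 % H2O2, EtOH, 0 °C → rt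
Reagents that add atoms: hydrogen peroxide, OO
Why: Molybdate-catalysed peroxide oxidation should take the sulfide to the sulfone chemoselectively in the presence of both alkenes and the free hydroxyl.

Step 22
Reactants: 35 cyclic sulfone
Product: 38 furanone-bridged (4Z)-cyclodecenol bis-silyl ether, via C4-bromo sulfone 36 (not isolated), via cis-episulfone 37 (not isolated)
Conditions: BrCl2C–CCl2Br, KOH/Al2O3, t-BuOH/THF, 0 °C → rt
Reagents that add atoms: none
Why: Ramberg–Bäcklund reaction with in situ halogenation: hydroxide on alumina deprotonates C4, the most acidic site because it is α to the sulfone and vinylogous to the C1 ketone through C2=C3, and the carbanion takes Br+ from the dibromide, which leaves only tetrachloroethene and bromide and no carbene. Deprotonation at C5 then closes the episulfone by a 3-exo-tet 1,3-displacement of bromide, forming the C4–C5 bond, and cheletropic loss of SO2 gives the alkene, so the ten-membered carbocycle arises by contraction of the eleven-membered ring and not by direct closure. No stereocentre is created; C4 is destroyed, which is why both C4 epimers converge, and C6, C7, C8 and C10 are untouched. The Z geometry is secured by the ring, which can hold only the cis-fused episulfone, and SO2 extrusion is stereospecific. Chemoselectivity rests on the C6 hydroxyl being an alkoxide under the conditions, a non-leaving group that blocks β-elimination from the C5 carbanion, and on the lactone being present only as silyl ethers. The closest known reaction type is the contraction of medium and large cyclic sulfones to cycloalkenes with KOH/Al2O3 and a polyhaloalkane.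

Step 23
Reactants: 39 angelic acid
Product: 40 (2Z)-2-methylbut-2-en-1-ol
Conditions: LiAlH4, Et2O, 0 °C → rt
Reagents that add atoms: none
Why: Hydride reduction of the carboxylic acid should give the allylic alcohol with the Z geometry retained.

Step 24
Reactants: 40 allylic alcohol
Product: 41 [(2S,3R)-2,3-dimethyloxiran-2-yl]methanol
Conditions: Ti(OiPr)4 (cat.), L-(+)-diethyl tartrate, t-BuOOH, 4 Å MS, CH2Cl2, −20 °C
Reagents that add atoms: tert-butyl hydroperoxide, CC(C)(C)OO
Why: Sharpless asymmetric epoxidation: the titanium (2R,3R)-tartrate complex should deliver oxygen to one face of the Z-allylic alcohol and set both epoxide centres, any minor enantiomer being removed later as a diastereomeric ester.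

Step 25
Reactants: 41 epoxy alcohol
Product: 43 (2R,3R)-2,3-dimethyloxirane-2-carboxylic acid, via epoxy aldehyde 42 (not isolated)
Conditions: TEMPO (cat.), PhI(OAc)2, MeCN/H2O, 0 °C → rt
Reagents that add atoms: water, O
Why: Nitroxyl-catalysed oxidation in aqueous acetonitrile should take the primary alcohol through the aldehyde hydrate to the acid without opening the epoxide.

Step 26
Reactants: 38 cyclodecenol; 43 epoxy acid
Product: 45 C6 epoxyangelate bis-silyl ether, via Yamaguchi mixed anhydride 44 (not isolated)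
Conditions: 2,4,6-Cl3C6H2COCl, Et3N, THF, rt; then 38, DMAP, toluene, rt → 40 °C
Reagents that add atoms: none
Why: Yamaguchi esterification should acylate the only free hydroxyl (C6), and the epoxy acid has no epimerisable or isomerisable position.

Step 27
Reactants: 45 ester
Product: 46 C8,C12-diol
Conditions: HF·pyridine, pyridine, THF, 0 °C → rt
Reagents that add atoms: none
Why: Buffered HF·pyridine should remove both silyl ethers under non-basic conditions that avoid O6→O8 acyl migration and spare the electron-poor glycidic ester.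

Step 28
Reactants: 46 diol
Product: 49 target CNP0258430.3, via hydroxy enal 47 (not isolated), via lactol 48 (not isolated)
Conditions: MnO2 (activated, excess), CH2Cl2, rt
Reagents that add atoms: none
Why: Allylic oxidation with MnO2 should convert the C12 alcohol into the enal, which closes with the C8 hydroxyl to the lactol and is oxidised again to the trans-fused α-methylene γ-lactone, while the non-allylic C8 hydroxyl is not oxidised directly.

**Compound list**

1 | (S)-lactic acid, (2S)-2-hydroxypropanoic acid | C[C@H](O)C(=O)O | starting material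
2 | (2S,5S)-2-tert-butyl-5-methyl-1,3-dioxolan-4-one | C[C@@H]1O[C@H](C(C)(C)C)OC1=O | intermediate
3 | allyl bromide, 3-bromoprop-1-ene | C=CCBr | starting material
4 | lithium enolate of 2, lithium (2S)-2-tert-butyl-5-methyl-1,3-dioxol-4-olate | [Li]OC1=C(C)O[C@H](C(C)(C)C)O1 | intermediate
5 | (2S,5R)-2-tert-butyl-5-methyl-5-(prop-2-en-1-yl)-1,3-dioxolan-4-one | C=CC[C@@]1(C)O[C@H](C(C)(C)C)OC1=O | intermediate
6 | (2S,5R)-2-tert-butyl-5-methyl-5-(prop-2-en-1-yl)-1,3-dioxolan-4-ol, both C4 epimers | C=CC[C@@]1(C)O[C@H](C(C)(C)C)OC1O | intermediate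
7 | (2R)-2-hydroxy-2-methylpent-4-enal | C=CC[C@@](C)(O)C=O | intermediate
8 | (3R)-3-methylhex-5-en-1-yn-3-ol | C=CC[C@@](C)(O)C#C | intermediate
9 | (3R)-3-methyl-3-[(trimethylsilyl)oxy]hex-5-en-1-yne | C=CC[C@@](C)(O[Si](C)(C)C)C#C | intermediate
10 | ozonide of 9, 3-{(2R)-2-methyl-2-[(trimethylsilyl)oxy]but-3-yn-1-yl}-1,2,4-trioxolane | C1OC(OO1)C[C@@](C)(O[Si](C)(C)C)C#C | intermediate
11 | (3R)-3-methyl-3-[(trimethylsilyl)oxy]pent-4-ynal (C8 aldehyde, C10 R) | O=CC[C@@](C)(O[Si](C)(C)C)C#C | intermediate
12 | 4-methyl hydrogen itaconate, 4-methoxy-2-methylidene-4-oxobutanoic acid | C=C(CC(=O)OC)C(=O)O | starting material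
13 | isobutyl carbonic mixed anhydride of 12 | C=C(CC(=O)OC)C(=O)OC(=O)OCC(C)C | intermediate
14 | methyl 3-(hydroxymethyl)but-3-enoate | C=C(CO)CC(=O)OC | intermediate
15 | methyl 3-({[tert-butyl(dimethyl)silyl]oxy}methyl)but-3-enoate | C=C(CO[Si](C)(C)C(C)(C)C)CC(=O)OC | intermediate
16 | 3-({[tert-butyl(dimethyl)silyl]oxy}methyl)but-3-enoic acid | C=C(CO[Si](C)(C)C(C)(C)C)CC(=O)O | intermediate
17 | (4R)-4-benzyl-1,3-oxazolidin-2-one | O=C1N[C@H](Cc2ccccc2)CO1 | starting material
18 | pivalic mixed anhydride of 16 | C=C(CO[Si](C)(C)C(C)(C)C)CC(=O)OC(=O)C(C)(C)C | intermediate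
19 | (4R)-4-benzyl-3-[3-({[tert-butyl(dimethyl)silyl]oxy}methyl)but-3-enoyl]-1,3-oxazolidin-2-one | C=C(CO[Si](C)(C)C(C)(C)C)CC(=O)N1[C@H](Cc2ccccc2)COC1=O | intermediate
20 | dibutylboron (Z)-enolate of 19 | CCCCB(CCCC)O/C(=C\C(=C)CO[Si](C)(C)C(C)(C)C)N1[C@H](Cc2ccccc2)COC1=O | intermediate
21 | (4R)-4-benzyl-3-[(2R,3S,5R)-2-(3-{[tert-butyl(dimethyl)silyl]oxy}prop-1-en-2-yl)-3-hydroxy-5-methyl-5-[(trimethylsilyl)oxy]hept-6-ynoyl]-1,3-oxazolidin-2-one | O=C1OC[C@@H](Cc2ccccc2)N1C(=O)[C@H](C(=C)CO[Si](C)(C)C(C)(C)C)[C@@H](O)C[C@@](C)(O[Si](C)(C)C)C#C | intermediate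
22 | (2R,3S,5R)-2-(3-{[tert-butyl(dimethyl)silyl]oxy}prop-1-en-2-yl)-3-hydroxy-N-methoxy-N,5-dimethyl-5-[(trimethylsilyl)oxy]hept-6-ynamide | CON(C)C(=O)[C@H](C(=C)CO[Si](C)(C)C(C)(C)C)[C@@H](O)C[C@@](C)(O[Si](C)(C)C)C#C | intermediate
23 | (3R,4S,6R)-3-(3-{[tert-butyl(dimethyl)silyl]oxy}prop-1-en-2-yl)-1-chloro-4-hydroxy-6-methyl-6-[(trimethylsilyl)oxy]oct-7-yn-2-one | ClCC(=O)[C@H](C(=C)CO[Si](C)(C)C(C)(C)C)[C@@H](O)C[C@@](C)(O[Si](C)(C)C)C#C | intermediate
24 | (2R,3R,4S,6R)-3-(3-{[tert-butyl(dimethyl)silyl]oxy}prop-1-en-2-yl)-1-chloro-6-methyl-6-[(trimethylsilyl)oxy]oct-7-yne-2,4-diol | ClC[C@H](O)[C@H](C(=C)CO[Si](C)(C)C(C)(C)C)[C@@H](O)C[C@@](C)(O[Si](C)(C)C)C#C | intermediate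
25 | (3R,5S,6R)-7-({[tert-butyl(dimethyl)silyl]oxy}methyl)-3-methyl-6-[(2R)-oxiran-2-yl]oct-7-en-1-yne-3,5-diol | C1O[C@@H]1[C@H](C(=C)CO[Si](C)(C)C(C)(C)C)[C@@H](O)C[C@@](C)(O)C#C | intermediate
26 | (3R,5S,6S)-5-{[tert-butyl(dimethyl)silyl]oxy}-7-({[tert-butyl(dimethyl)silyl]oxy}methyl)-3-methyl-6-[(2R)-oxiran-2-yl]oct-7-en-1-yn-3-ol | C1O[C@@H]1[C@H](C(=C)CO[Si](C)(C)C(C)(C)C)[C@@H](O[Si](C)(C)C(C)(C)C)C[C@@](C)(O)C#C | intermediate
27 | 2-chloropropanoyl chloride (racemic) | CC(Cl)C(=O)Cl | starting material
28 | 2-chloro-N-methoxy-N-methylpropanamide (racemic) | CC(Cl)C(=O)N(C)OC | intermediate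
29 | dilithium alkoxide acetylide of 26 | C1O[C@@H]1[C@H](C(=C)CO[Si](C)(C)C(C)(C)C)[C@@H](O[Si](C)(C)C(C)(C)C)C[C@@](C)(O[Li])C#C[Li] | intermediate
30 | γ-hydroxy ynone: C10 carbinol (R) joined through C1≡C2 to the C3 ketone bearing CH(Cl)CH3 (C4, both epimers); C5–C6 epoxide, C8 and C12 silyl ethers | C1O[C@@H]1[C@H](C(=C)CO[Si](C)(C)C(C)(C)C)[C@@H](O[Si](C)(C)C(C)(C)C)C[C@@](C)(O)C#CC(=O)C(C)Cl | intermediate
31 | (2R)-2-{(2S,3S)-2-{[tert-butyl(dimethyl)silyl]oxy}-4-({[tert-butyl(dimethyl)silyl]oxy}methyl)-3-[(2R)-oxiran-2-yl]pent-4-en-1-yl}-5-(1-chloroethyl)-2-methylfuran-3(2H)-one, both epimers at the chloroethyl carbon | C1O[C@@H]1[C@H](C(=C)CO[Si](C)(C)C(C)(C)C)[C@@H](O[Si](C)(C)C(C)(C)C)C[C@@]2(C)OC(=CC2=O)C(C)Cl | intermediate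
32 | C4 thioacetate corresponding to 31 (SC(O)CH3 in place of Cl) | C1O[C@@H]1[C@H](C(=C)CO[Si](C)(C)C(C)(C)C)[C@@H](O[Si](C)(C)C(C)(C)C)C[C@@]2(C)OC(=CC2=O)C(C)SC(C)=O | intermediate
33 | caesium C4 thiolate from 32 | C1O[C@@H]1[C@H](C(=C)CO[Si](C)(C)C(C)(C)C)[C@@H](O[Si](C)(C)C(C)(C)C)C[C@@]2(C)OC(=CC2=O)C(C)[S-].[Cs+] | intermediate
34 | eleven-membered cyclic sulfide (S between C4 and C5; free C6 OH; C8 and C12 silyl ethers; 6R,7S,8S,10R; C4 epimers) | CC(C)(C)[Si](C)(C)O[C@H]1C[C@@]2(C)OC(=CC2=O)C(C)SC[C@H](O)[C@@H]1C(=C)CO[Si](C)(C)C(C)(C)C | intermediate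
35 | eleven-membered cyclic sulfone, key-step precursor (6R,7S,8S,10R; C4 epimers) | CC(C)(C)[Si](C)(C)O[C@H]1C[C@@]2(C)OC(=CC2=O)C(C)S(=O)(=O)C[C@H](O)[C@@H]1C(=C)CO[Si](C)(C)C(C)(C)C | intermediate
36 | C4-bromo derivative of sulfone 35 | CC(C)(C)[Si](C)(C)O[C@H]1C[C@@]2(C)OC(=CC2=O)C(C)(Br)S(=O)(=O)C[C@H](O)[C@@H]1C(=C)CO[Si](C)(C)C(C)(C)C | intermediate
37 | cis-fused episulfone (thiirane 1,1-dioxide across C4–C5) | CC(C)(C)[Si](C)(C)O[C@H]1C[C@@]2(C)OC(=CC2=O)C3(C)C(S3(=O)=O)[C@H](O)[C@@H]1C(=C)CO[Si](C)(C)C(C)(C)C | intermediate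
38 | furanone-bridged (4Z)-cyclodecene, key-step product (free C6 OH; C8 and C12 silyl ethers; 6S,7S,8S,10R) | CC(C)(C)[Si](C)(C)O[C@H]1C[C@@]2(C)OC(=CC2=O)/C(C)=C\[C@H](O)[C@@H]1C(=C)CO[Si](C)(C)C(C)(C)C | intermediate
39 | angelic acid, (2Z)-2-methylbut-2-enoic acid | C/C=C(/C)C(=O)O | starting material
40 | (2Z)-2-methylbut-2-en-1-ol | C/C=C(/C)CO | intermediate
41 | [(2S,3R)-2,3-dimethyloxiran-2-yl]methanol | OC[C@]1(C)O[C@@H]1C | intermediate
42 | (2R,3R)-2,3-dimethyloxirane-2-carbaldehyde | O=C[C@]1(C)O[C@@H]1C | intermediate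
43 | (2R,3R)-2,3-dimethyloxirane-2-carboxylic acid | OC(=O)[C@]1(C)O[C@@H]1C | intermediate
44 | (2R,3R)-2,3-dimethyloxirane-2-carboxylic 2,4,6-trichlorobenzoic anhydride | O=C(OC(=O)[C@]1(C)O[C@@H]1C)c1c(Cl)cc(Cl)cc1Cl | intermediate
45 | C6 (2R,3R)-epoxyangelate of 38 (6S,7S,8S,10R) | CC(C)(C)[Si](C)(C)O[C@H]1C[C@@]2(C)OC(=CC2=O)/C(C)=C\[C@H](OC(=O)[C@]3(C)O[C@@H]3C)[C@@H]1C(=C)CO[Si](C)(C)C(C)(C)C | intermediate
46 | C8,C12-diol C6 epoxyangelate (6S,7R,8S,10R) | O[C@H]1C[C@@]2(C)OC(=CC2=O)/C(C)=C\[C@H](OC(=O)[C@]3(C)O[C@@H]3C)[C@@H]1C(=C)CO | intermediate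
47 | C12 enal with free C8 OH | O[C@H]1C[C@@]2(C)OC(=CC2=O)/C(C)=C\[C@H](OC(=O)[C@]3(C)O[C@@H]3C)[C@@H]1C(=C)C=O | intermediate
48 | C12 lactol (both C12 epimers) | C=C1C(O)O[C@H]2C[C@@]3(C)OC(=CC3=O)/C(C)=C\[C@H](OC(=O)[C@]4(C)O[C@@H]4C)[C@H]12 | intermediate
49 | target CNP0258430.3 (6S,7R,8S,10R; epoxyangelate 2R,3R; 4Z) | C=C1C(=O)O[C@H]2C[C@@]3(C)OC(=CC3=O)/C(C)=C\[C@H](OC(=O)[C@]3(C)O[C@@H]3C)[C@H]12 | target

**Step count**

Total: 28 steps. Longest linear sequence: 20 steps (1–6, 11–16, 18–22, 26–28).

**Steps most likely to fail**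

1. Step 22. The ring contraction may be undercut by retro-aldol-type opening of the C6 alkoxide next to the sulfone, by migration of the C8 silyl group to O6 under hydroxide, or by halogenation that is slow relative to these. The fallback separates halogenation from elimination and runs both cold. It sets out from sulfone 35, whose O6,C4-dianion (LiN(SiMe3)2, THF, −78 °C) should be chlorinated by Cl3C–CCl3 to give the isolated C4-chloro sulfone F1. Treating F1 with KOt-Bu in THF at −78 → 0 °C (classical Ramberg–Bäcklund reaction of a preformed α-halo sulfone) should then give the episulfone and, after loss of SO2, return to the route at 38.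

2. Step 20. Intermolecular thiolate–epoxide oligomerisation may outrun the medium-ring closure because intramolecular epoxide opening is slow. The fallback closes the ring by SN2 at a primary iodide instead. It sets out from thioacetate 32, isolated this time. LiI/AcOH in THF should open the epoxide to the iodohydrin thioacetate F2, and Et3SiCl/imidazole should cap O6 to give the triethylsilyl ether F3, so that the epoxide cannot re-form. Cs2CO3 in degassed MeOH/DMF at high dilution should then free the thiolate and displace the iodide (caesium-thiolate SN2 macrocyclisation) to give the O6-silylated cyclic sulfide F4. Pyridinium p-toluenesulfonate in MeOH should remove the triethylsilyl group selectively and come back to the route at 34.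

3. Step 19. The gold-catalysed hydration–cyclodehydration may stall, or adventitious acid may open the terminal epoxide. The fallback uses the classical amine-mediated furanone synthesis on a substrate without the chloride. It sets out from alkynol 26, whose dilithio derivative should be acylated by N-methoxy-N-methylpropanamide to give the ethyl ynone F5. Diethylamine should add in conjugate fashion to give the enaminone F6, and dilute aqueous acetic acid in THF should hydrolyse and cyclodehydrate it to the 5-ethylfuranone F7. Kinetic γ-deprotonation of this 5-alkyl-3(2H)-furanone (LiN(SiMe3)2, THF, −78 °C) and trapping with N-bromosuccinimide should give the C4 bromide F8. KSC(O)CH3 in DMF then returns to the route at thioacetate 32.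

Further compounds
F1 | step 22 | C4-chloro derivative of sulfone 35 | CC(C)(C)[Si](C)(C)O[C@H]1C[C@@]2(C)OC(=CC2=O)C(C)(Cl)S(=O)(=O)C[C@H](O)[C@@H]1C(=C)CO[Si](C)(C)C(C)(C)C
F2 | step 20 | C5 iodohydrin C4 thioacetate | IC[C@H](O)[C@H](C(=C)CO[Si](C)(C)C(C)(C)C)[C@@H](O[Si](C)(C)C(C)(C)C)C[C@@]1(C)OC(=CC1=O)C(C)SC(C)=O
F3 | step 20 | O6-triethylsilyl ether of F2 | IC[C@H](O[Si](CC)(CC)CC)[C@H](C(=C)CO[Si](C)(C)C(C)(C)C)[C@@H](O[Si](C)(C)C(C)(C)C)C[C@@]1(C)OC(=CC1=O)C(C)SC(C)=O
F4 | step 20 | O6-triethylsilyl ether of cyclic sulfide 34 | CC(C)(C)[Si](C)(C)O[C@H]1C[C@@]2(C)OC(=CC2=O)C(C)SC[C@H](O[Si](CC)(CC)CC)[C@@H]1C(=C)CO[Si](C)(C)C(C)(C)C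
F5 | step 19 | ethyl ynone (propanoyl analogue of 30) | C1O[C@@H]1[C@H](C(=C)CO[Si](C)(C)C(C)(C)C)[C@@H](O[Si](C)(C)C(C)(C)C)C[C@@](C)(O)C#CC(=O)CC
F6 | step 19 | C1 diethylamino enaminone | C1O[C@@H]1[C@H](C(=C)CO[Si](C)(C)C(C)(C)C)[C@@H](O[Si](C)(C)C(C)(C)C)C[C@@](C)(O)C(=CC(=O)CC)N(CC)CC
F7 | step 19 | 5-ethyl-3(2H)-furanone epoxide | C1O[C@@H]1[C@H](C(=C)CO[Si](C)(C)C(C)(C)C)[C@@H](O[Si](C)(C)C(C)(C)C)C[C@@]2(C)OC(=CC2=O)CC
F8 | step 19 | 5-(1-bromoethyl)-3(2H)-furanone epoxide | C1O[C@@H]1[C@H](C(=C)CO[Si](C)(C)C(C)(C)C)[C@@H](O[Si](C)(C)C(C)(C)C)C[C@@]2(C)OC(=CC2=O)C(C)Br
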